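All constants are assumed; what happens was integrated by code.

I decide first which given numbers I must know well, and which a rough value will serve.

    first end groups + second end groups → links (k1 = 4.92 × 10⁻⁴ M⁻¹ s⁻¹)
    first end groups + second end groups → rings, rate k2*[first end groups] as long as [second end groups] is above zero (k2 = 1.96 × 10⁻⁵ s⁻¹)
    2 second end groups → self-condensation product (k3 = 1.19 × 10⁻⁴ M⁻¹ s⁻¹)
    second end groups + protic impurity → quenched reagent (k4 = 9.72 × 10⁻⁴ M⁻¹ s⁻¹)
    first end groups + links ⇌ idle adduct, settled at all times (K5 = 17.0 M⁻¹)

first end groups 20 mM; second end groups 1.00 equiv; protic impurity 6.00 mM; time 15 d

- percent here means first end groups units held: one idle adduct counts as two
- what is said of links includes idle adduct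
- two of one species on the left: rate k times its square, two consumed each time
- in an amount of links, one idle adduct counts as one links
- the reaction counts as stopped when no species that holds the first end groups changes by six tenths of a point or more over the second half of the time
- run time (flask): 15 d

- why nothing more happens at 15 d, or that something still does (it is still moving / all of the first end groups has reacted / the second end groups has run out first)
- share of the first end groups used up at 15 d
- links at 15 d, in percent of the first end groups charged
- rings at 15 d, in percent of the first end groups charged

- The time needs little care: the half-life of the first end groups by the link step alone, with second end groups as charged, 0.82 d, is far shorter than 15 d, so I expect the flask to stop well before then.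
- The balance constant needs little care too: its product with the charged first end groups is 0.34, so at most a quarter of the links sit as idle adduct, and links form more slowly than rings.
- The self-condensation and impurity constants need moderate care, because they take second end groups and no first end groups from a one-to-one charge, so the second end groups should run out first. Together they take 26.5% of the second end groups' use at the start. That share shrinks as [B], the concentration of second end groups, falls, so as a rough mean I divide it by two, to 13.2%, and expect 86.8% of the first end groups used.
- The link and ring constants must be known well, but through their quotient. I call it the crossover concentration, B* = k2/k1 = 39.8 mM, and while [B] is above zero the rate of rings over the rate of links equals B*/[B], since [first end groups] cancels.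
- This selectivity factor starts at 1.99 and climbs as [B] falls. Taking the mean [B] as half the charge gives 3.98, so I expect links 17.4% and rings 69.4%.
- The forecast says the second end groups has run out first, with 83% used, links 15.4% and rings 67.5%, holding that “the first-order ring closure outruns linking by about two to one”. My figure for use is higher by 3.8 percentage points.
- The simulation gives the second end groups has run out first, with 83.2% used, links 15.0% and rings 67.4%; second end groups already stand at 0% of their charge after 1.50 d.
- In this flask, final rings over final links is 4.49 against my 3.98, so B* puts the mean [B] at 8.86 mM. The neighbour flask, charged with 0.600 equiv of second end groups, starts at 12.0 mM, so the same reckoning gives 6.64. That flask ends with links 6.60% and rings 47.3%, a ratio of 7.17, and with 45.2% of its first end groups left.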